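## Structural features

- The target is a dimeric isoflavan. Chroman 1 (benzo ring A, pyran ring C) carries the 2-hydroxy-4-methoxyphenyl ring B on C3. On C4 it carries a 1,2,4,5-tetrasubstituted benzene (ring D) that is also the C3′ aryl group of chroman 2 (benzo ring E, pyran ring F).
- C3 and C4 of chroman 1 are adjacent stereocentres with the two aryl groups trans (3R,4S). The third centre, C3′ (R), lies across ring D and has to be set on its own.
- Fragile features are four free phenols on electron-rich rings, two methyl ethers that must survive every deprotection, and the benzylic hydrogens at C3, C4 and C3′.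
- The real difficulty is the crowded C3–C4 unit: a diarylmethine C4 flanked by two ortho-oxygenated arenes next to a benzylic C3, to be fixed in relative and absolute sense, while six oxygen functions are kept distinct.
- In ring A, C8a (O1) is ortho and C7 (OH) is para to C4a, the carbon bonded to C4. A vinylketene–siloxyalkyne benzannulation delivers exactly this pattern, so ring A can be grown from a two-carbon alkenyl arm on C4 (future C4a and C5) once C3 and C4 stand in an open chain.
- C2 is then only a CH2 group between C3 and O1 and can be closed last by etherification.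

## Logic of the disconnections

- **42 to 41.** Cut: the three phenolic O–CH2Ph bonds on rings B, D and E. Reason: these ethers withstand base, hydride, fluoride and light above 300 nm and leave under neutral hydrogenolysis. Gain: only the ring A phenol of 41 is free. Demand: 41 must hold no other hydrogenolysable C–O bond, which is the case.
- **41 to 40.** Cut: O1–C2 of ring C. Reason: C2 is a non-stereogenic primary carbon, ideal for intramolecular displacement. Gain: chroman 1 becomes an open 1,2-diaryl-1-arylpropane chain. Demand: only the ortho hydroxyl of ring A may alkylate; it alone can reach C2 through a six-membered transition state.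
- **40 to 39.** Cut: the C2–O–Si and ring A C7–O–Si bonds. Reason: both silyl groups are what the earlier steps require. Gain: none in skeleton, but full orthogonality to benzyl. Demand: fluoride must leave the benzyl ethers alone.
- **39 to 31 and 34.** Cut: C8a–C4a, C8a–C8 and C7–C6 of ring A. Reason: the hindered C4–aryl bond is never made by coupling, and the oxygen pattern of ring A comes out of the annulation by itself. Gain: a whole arene is removed and an acyclic enone with two stereocentres remains. Demand: a ketene must be generated under neutral conditions next to two stereocentres and trapped faster than it dimerises; the alkene must be E.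
- **34 to 32.** Cut: the C–O and O–Si bonds. Reason: 34 is not a stock chemical. Demand: oxygen transfer to a C2 anion without double metalation.
- **31 to 29 to 28.** Cut: the C=N2 bond, then the C4a=C5 double bond. Reason: the diazo group is put on a methyl ketone without strong electrophiles, and the enone arises by exchanging the alkene terminus. Gain: 28 carries only a propenyl group. Demand: kinetic enolisation at the methyl group, and metathesis at a hindered internal alkene without double-bond migration.
- **28 to 27 to 26.** Cut: the O–Si bond, then the C2 oxidation level. Gain: a γ,δ-unsaturated acid, the retron of a [3,3] shift. Demand: none beyond chemoselective hydride reduction.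
- **26 to 23.** Cut: the C3–C4 σ bond. Reason: a chair sigmatropic shift sets both centres at once and transfers chirality from one carbinol carbon. Gain: two stereocentres reduce to one, and the two aryl halves separate. Demand: one enolate geometry and a concerted pathway.
- **23 to 22 and 5.** Cut: the ester C–O bond. Demand: acylation without ionising an electron-rich allylic alcohol.
- **22 to 18 and 21; 21 to 19.** Cut: the ring D C1–alkenyl bond, then C–B. Reason: the carbinol centre comes from a commercial enantiopure alkynol and the alkene geometry from syn hydroboration. Demand: coupling at an ortho-substituted, electron-rich bromide.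
- **18 to 17 to 15.** Cut: O1′–C2′, then the acyl C–N and phenolic O–Si bonds. Gain: chroman 2 becomes an α-aryl-β-arylpropanoyl imide. Demand: only one phenol may be free at ring closure.
- **15 to 9 and 14.** Cut: C3′–C4′. Reason: auxiliary-controlled enolate alkylation sets C3′ reliably. Demand: a reactive but labile benzylic bromide and a cold enolate.
- **9 to 6 and 7; 6 to 5; 5 to 4 to 2 to 1.** Cut: N-acyl, C–Br, the nitrile carbon–benzylic carbon bond, and O–Bn. Reason and gain: 5 serves twice, as the ring B half and, after bromination, as the ring D half.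
- **14 to 13 to 12 to 11 to 10.** Cut: C–Br, C–H, O–Si, O–Bn. Demand: selective benzylation of the 4-hydroxyl.

## Other disconnections considered

**Alternative 1:**
- Cut: C3–ring B and C4–ring A in an open chain, with C2 still absent.
- Forward key step: alkenyl boronate A1 and aryllithium A2 form a boron ate complex. An arylpalladium species from triflate A3 (Pd(OAc)2 with a chiral bisphosphine) then triggers a 1,2-metallate shift. The ring B aryl moves from boron to the α-carbon while ring A is delivered to the β-carbon from the opposite face, giving boronate A4.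
- In favour: three fragments, two C–C bonds and both stereocentres arise in one catalytic step. Anti addition across the E-alkene leads to the relative configuration that ends as the trans chroman. Ring A arrives ready-made, so no diazo compound, siloxyalkyne or light is needed.
- Against: such shifts are best established for unsubstituted vinyl boron ate complexes. Here three ortho-oxygenated aryl groups meet on two adjacent carbons. Direct Suzuki coupling without shift, or β-hydride elimination from the benzylic palladium intermediate, can take over. C2 must still be inserted into the hindered secondary boronate A4 (Matteson homologation, oxidation) before deprotection and ring closure.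
- Comparison on structure: both plans fix C3 and C4 in an open chain and close ring C last through O1–C2.
- Comparison on mechanism: catalyst control is the equal of the chair shift for relative configuration, since both are stereospecific. It is the better one for freedom of absolute configuration, and the weaker one in precedent for this substitution pattern.
- Comparison on step economy: the alternative is better, roughly six or seven operations from 18 to the closed chroman against ten.

**Alternative 2:**
- Cut: C4a′–C8a′ and C5′–C6′ of ring E.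
- Forward key step: diene A6 adds to 2-nitroalkene A5. Acid work-up expels HNO2, methanol and the silyl groups and leaves resorcinol A7.
- In favour: it is thermal, uses a simple reagent, and the nitro group dictates the regiochemistry. Both ring E oxygens appear unprotected in one operation. No diazo compound or lamp is needed; on operational simplicity it is the better plan.
- Against: the ring made is the remote ring E, which carries no stereocentre and is bought cheaply as an aldehyde in the chosen plan. All of chroman 1 must already be present in A5 and needs its own solution. A 2-nitro-1-alkene with a free CH2 terminus polymerises and isomerises easily. The nitrous acid set free can nitrosate the electron-rich rings. Building A5 adds linear steps on the most valuable intermediate.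
- Comparison on structure: regiocontrol of the ring-forming event is equal to that of the chosen annulation.
- Comparison on mechanism: polar cycloaddition and elimination against a photochemical ketene cascade; the alternative is simpler.
- Comparison on step economy: worse, because an extra ring is constructed and the core problem stays unsolved.

**Alternative 3:**
- Cut: the C4–C4a bond, closing ring C and setting C4 at the very end.
- Forward key step: anodic two-electron oxidation of phenol A8 gives p-quinone methide A9. The ortho position of the tethered ring A ether attacks it to give A10.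
- In favour: the closure is biomimetic in style and all arenes are in place. Only C3 and C3′ need prior control, and both could come from the same enolate alkylation. On step economy and convergence it is the better plan.
- Against: A8 contains three further resorcinol-type ethers whose oxidation potentials lie close to that of the phenol. The ring D phenol also has a tertiary benzylic hydrogen at C3′ in its ortho position, so an ortho-quinone methide there would scramble C3′. Solvent can trap A9. The trans arrangement at C4 rests on substrate control in the ring-closing transition state.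
- Comparison on structure: equal in the final ring system, with fewer protecting-group changes.
- Comparison on mechanism: C4 is set by facial bias in a cation–arene closure, against stereospecific chirality transfer in the chosen plan; the chosen plan is the more predictable one.
- Comparison on step economy: the alternative is better.

Key step: step 22

**Remarks before the steps**

- ArB = 2-(benzyloxy)-4-methoxyphenyl. ArD = 4-(benzyloxy)-5-[(3R)-7-(benzyloxy)chroman-3-yl]-2-methoxyphenyl, numbered from the bonding carbon. Primed locants belong to chroman 2.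
- Assumption: triisopropylsiloxyacetylene is not a stock chemical and is made in step 21. Metal salts of a numbered compound (enolates, alkoxides, lithium acetylide) carry no number of their own.
- The diazo enone 31 and the phenol 39 have the same spatial arrangement at the two adjacent centres as 42. The descriptors of 31 differ from (3R,4S) only because the CIP priorities change.
- The diazo group is introduced by diazo transfer to a methyl ketone and not by acylation of diazomethane, because an enoyl chloride also undergoes dipolar addition at its C=C bond.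

## Steps

Step 1
Reactants: 1 2-hydroxy-4-methoxybenzaldehyde
Product: 2 2-(benzyloxy)-4-methoxybenzaldehyde
Conditions: BnBr, K2CO3, DMF, 60 °C
Reagents that add atoms: benzyl bromide, BrCc1ccccc1
Why: Williamson etherification; the hydrogen-bonded ortho hydroxyl needs warm DMF, and no other site competes.

Step 2
Reactants: 2 2-(benzyloxy)-4-methoxybenzaldehyde
Product: 4 2-[2-(benzyloxy)-4-methoxyphenyl]acetonitrile, via tosylvinylformamide adduct 3 (not isolated)
Conditions: TosMIC, t-BuOK, DME, −35 °C; then MeOH, 65 °C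
Reagents that add atoms: p-toluenesulfonylmethyl isocyanide, Cc1ccc(S(=O)(=O)C[N+]#[C-])cc1
Why: Van Leusen reductive cyanation: the TosMIC anion adds to the aldehyde and the oxazoline opens to 3; methanolysis removes the formyl group and loss of sulfinate leaves the homologated nitrile.

Step 3
Reactants: 4 2-[2-(benzyloxy)-4-methoxyphenyl]acetonitrile
Product: 5 2-[2-(benzyloxy)-4-methoxyphenyl]acetic acid
Conditions: NaOH, EtOH/H2O, 90 °C; then HCl (aq)
Reagents that add atoms: water, O
Why: Base hydrolysis of the nitrile through the amide; aryl benzyl and methyl ethers are inert to hydroxide.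

Step 4
Reactants: 5 2-[2-(benzyloxy)-4-methoxyphenyl]acetic acid
Product: 6 2-[2-(benzyloxy)-5-bromo-4-methoxyphenyl]acetic acid
Conditions: NBS, MeCN, 0 → 25 °C
Reagents that add atoms: N-bromosuccinimide, O=C1CCC(=O)N1Br
Why: Electrophilic aromatic bromination; C5 is para to the benzyloxy and ortho to the methoxy group and unhindered, while C3 lies between two alkoxy groups and C6 is meta to both, so one regioisomer is expected.

Step 5
Reactants: 6 2-[2-(benzyloxy)-5-bromo-4-methoxyphenyl]acetic acid; 7 (R)-4-benzyloxazolidin-2-one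
Product: 9 (R)-4-benzyl-3-{2-[2-(benzyloxy)-5-bromo-4-methoxyphenyl]acetyl}oxazolidin-2-one, via mixed pivalic anhydride 8 (not isolated)
Conditions: t-BuCOCl, Et3N, THF, −20 °C; then 7, LiCl, 25 °C
Reagents that add atoms: none
Why: N-Acylation of the auxiliary through the mixed anhydride; the hindered pivaloyl carbonyl steers attack to the arylacetyl carbonyl, and LiCl with Et3N activates the oxazolidinone without strong base.

Step 6
Reactants: 10 2,4-dihydroxybenzaldehyde
Product: 11 4-(benzyloxy)-2-hydroxybenzaldehyde
Conditions: BnBr, NaHCO3, MeCN, 80 °C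
Reagents that add atoms: benzyl bromide, BrCc1ccccc1
Why: Williamson etherification under weak base; the 2-hydroxyl is held in a hydrogen bond to the formyl group and is less acidic, so the 4-hydroxyl reacts selectively.

Step 7
Reactants: 11 4-(benzyloxy)-2-hydroxybenzaldehyde
Product: 12 4-(benzyloxy)-2-[(tert-butyldimethylsilyl)oxy]benzaldehyde
Conditions: TBSCl, imidazole, DMF, 25 °C
Reagents that add atoms: tert-butyldimethylsilyl chloride, CC(C)(C)[Si](C)(C)Cl
Why: Silylation of the remaining phenol; this temporary mask keeps the future O1′ distinct from the benzyl ethers until ring F is closed.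

Step 8
Reactants: 12 4-(benzyloxy)-2-[(tert-butyldimethylsilyl)oxy]benzaldehyde
Product: 13 {4-(benzyloxy)-2-[(tert-butyldimethylsilyl)oxy]phenyl}methanol
Conditions: NaBH4, MeOH/THF, 0 °C
Reagents that add atoms: none
Why: Borohydride reduction of the aldehyde; a short time at 0 °C and a neutral quench keep the aryl silyl group from migrating to the new alkoxide.

Step 9
Reactants: 13 {4-(benzyloxy)-2-[(tert-butyldimethylsilyl)oxy]phenyl}methanol
Product: 14 4-(benzyloxy)-2-[(tert-butyldimethylsilyl)oxy]benzyl bromide
Conditions: CBr4, PPh3, CH2Cl2, 0 °C; used at once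
Reagents that add atoms: carbon tetrabromide, BrC(Br)(Br)Br
Why: Appel bromination under neutral conditions that spare the aryl silyl ether; the electron-rich benzylic bromide is not stored.

Step 10
Reactants: 9 (R)-4-benzyl-3-{2-[2-(benzyloxy)-5-bromo-4-methoxyphenyl]acetyl}oxazolidin-2-one; 14 4-(benzyloxy)-2-[(tert-butyldimethylsilyl)oxy]benzyl bromide
Product: 15 (R)-4-benzyl-3-[(2R)-2-[2-(benzyloxy)-5-bromo-4-methoxyphenyl]-3-{4-(benzyloxy)-2-[(tert-butyldimethylsilyl)oxy]phenyl}propanoyl]oxazolidin-2-one
Conditions: NaHMDS, THF, −78 °C; then 14, −78 → −40 °C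
Reagents that add atoms: none
Why: Evans asymmetric alkylation: the chelated (Z)-sodium enolate of 9 is attacked by the benzylic bromide on the face opposite to the benzyl group of the (R)-auxiliary, which sets C3′ as (R); the low temperature holds back ketene formation from the arylacetyl enolate.

Step 11
Reactants: 15 alkylated imide (name as under step 10)
Product: 17 5-(benzyloxy)-2-{(2R)-2-[2-(benzyloxy)-5-bromo-4-methoxyphenyl]-3-hydroxypropyl}phenol, via silyl ether alcohol 16 (not isolated)
Conditions: LiBH4, MeOH, THF, 0 °C; then K2CO3, MeOH, 25 °C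
Reagents that add atoms: none
Why: Reductive removal of the auxiliary by hydride attack at the exocyclic carbonyl (the aryl bromide is inert to LiBH4), followed in the same flask by base-catalysed methanolysis of the phenolic silyl ether; after reduction C3′ is no longer enolisable.

Step 12
Reactants: 17 5-(benzyloxy)-2-{(2R)-2-[2-(benzyloxy)-5-bromo-4-methoxyphenyl]-3-hydroxypropyl}phenol
Product: 18 (3R)-7-(benzyloxy)-3-[2-(benzyloxy)-5-bromo-4-methoxyphenyl]chromane
Conditions: PPh3, DIAD, THF, 0 → 25 °C
Reagents that add atoms: none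
Why: Mitsunobu etherification: the only free phenol displaces the activated primary alcohol (6-exo-tet) and closes ring F; the stereocentre is adjacent to the reacting carbon and is not touched.

Step 13
Reactants: 19 (S)-but-3-yn-2-ol
Product: 21 (2S,3E)-4-(4,4,5,5-tetramethyl-1,3,2-dioxaborolan-2-yl)but-3-en-2-ol, via O-borylated alkenyl boronate 20 (not isolated)
Conditions: pinacolborane (2.2 equiv), 25 °C; Cp2Zr(H)Cl (5 mol %), Et3N (10 mol %), CH2Cl2, 40 °C; then NH4Cl (aq)
Reagents that add atoms: pinacolborane, [H]B1OC(C)(C)C(C)(C)O1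
Why: Zirconium-catalysed syn hydroboration of the terminal alkyne places boron on the terminal carbon and gives the (E)-alkenyl boronate; the hydroxyl is masked in the flask as its borate and freed on work-up, and the carbinol centre is not involved.

Step 14
Reactants: 18 (3R)-7-(benzyloxy)-3-[2-(benzyloxy)-5-bromo-4-methoxyphenyl]chromane; 21 (2S,3E)-4-(4,4,5,5-tetramethyl-1,3,2-dioxaborolan-2-yl)but-3-en-2-ol
Product: 22 (2S,3E)-4-ArD-but-3-en-2-ol
Conditions: Pd(OAc)2, SPhos, K3PO4, THF/H2O, 60 °C
Reagents that add atoms: none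
Why: Suzuki–Miyaura coupling with retention of alkene geometry; the biaryl phosphine promotes oxidative addition of the electron-rich, ortho-substituted bromide, and both stereocentres are spectators.

Step 15
Reactants: 22 (2S,3E)-4-ArD-but-3-en-2-ol; 5 2-[2-(benzyloxy)-4-methoxyphenyl]acetic acid
Product: 23 (2S,3E)-4-ArD-but-3-en-2-yl 2-ArB-acetate
Conditions: EDC·HCl, DMAP, CH2Cl2, 0 → 25 °C
Reagents that add atoms: none
Why: Steglich esterification; acyl transfer under neutral conditions forms the acyl–oxygen bond only, so the easily ionised allylic carbinol keeps its (S) configuration.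

Step 16
Reactants: 23 (2S,3E)-4-ArD-but-3-en-2-yl 2-ArB-acetate
Product: 26 (2R,3R,4E)-2-ArB-3-ArD-hex-4-enoic acid, via silyl ketene acetal 24 (not isolated), via trimethylsilyl ester 25 (not isolated)
Conditions: LiHMDS, Me3SiCl, THF/DMPU, −78 → 25 °C; then 1 M HCl
Reagents that add atoms: none
Why: Ireland–Claisen rearrangement: the arylacetate gives the Z(O)-enolate (aryl cis to the oxygen anion, reinforced by DMPU), trapped as the (Z)-ketene acetal 24. In the chair transition state the carbinol methyl group is equatorial, so the (S) centre fixes the face of the E-alkene (C4), and the equatorial ArB fixes C3. The result is the syn acid with an (E)-propenyl group.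

Step 17
Reactants: 26 (2R,3R,4E)-2-ArB-3-ArD-hex-4-enoic acid
Product: 27 (2R,3R,4E)-2-ArB-3-ArD-hex-4-en-1-ol
Conditions: LiAlH4, THF, 0 °C
Reagents that add atoms: none
Why: Hydride reduction of the acid to the primary alcohol that becomes C2; after this step no enolisable carbonyl is left next to C3.

Step 18
Reactants: 27 (2R,3R,4E)-2-ArB-3-ArD-hex-4-en-1-ol
Product: 28 tert-butyl{[(2R,3R,4E)-2-ArB-3-ArD-hex-4-en-1-yl]oxy}dimethylsilane
Conditions: TBSCl, imidazole, DMF, 25 °C
Reagents that add atoms: tert-butyldimethylsilyl chloride, CC(C)(C)[Si](C)(C)Cl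
Why: Silylation; a free hydroxyl would later add to the enone (oxa-Michael) or to the ketene.

Step 19
Reactants: 28 tert-butyl{[(2R,3R,4E)-2-ArB-3-ArD-hex-4-en-1-yl]oxy}dimethylsilane
Product: 29 (3E,5R,6R)-6-ArB-5-ArD-7-[(tert-butyldimethylsilyl)oxy]hept-3-en-2-one
Conditions: methyl vinyl ketone (5 equiv), second-generation Hoveyda–Grubbs catalyst (5 mol %), 1,4-benzoquinone (10 mol %), CH2Cl2, 40 °C
Reagents that add atoms: methyl vinyl ketone, CC(=O)C=C
Why: Olefin cross-metathesis exchanges the methyl-bearing terminus for the acetyl-bearing one with loss of propene and favours the E-enone; benzoquinone suppresses ruthenium hydride species that would move the double bond toward ring D.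

Step 20
Reactants: 29 (3E,5R,6R)-6-ArB-5-ArD-7-[(tert-butyldimethylsilyl)oxy]hept-3-en-2-one
Product: 31 (3E,5R,6R)-6-ArB-5-ArD-7-[(tert-butyldimethylsilyl)oxy]-1-diazohept-3-en-2-one, via trifluoroacetyl ketone 30 (not isolated)
Conditions: LiHMDS, THF, −78 °C; CF3CO2CH2CF3; then MsN3, Et3N, H2O, MeCN, 25 °C
Reagents that add atoms: methanesulfonyl azide, CS(=O)(=O)N=[N+]=[N-]
Why: Detrifluoroacetylative diazo transfer: kinetic deprotonation at the methyl group (the hindered C5–H is not removed at −78 °C) and trifluoroacetylation give 30, which takes the diazo group from the sulfonyl azide and loses the trifluoroacetyl group as the N-sulfonyl amide; the enone double bond never meets diazomethane.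

Step 21
Reactants: 32 acetylene
Product: 34 (ethynyloxy)triisopropylsilane, via lithium ethynolate 33 (not isolated)
Conditions: n-BuLi, THF, −78 °C (excess C2H2); t-BuOOLi (from t-BuOOH and LiHMDS), −78 → −20 °C; i-Pr3SiOTf, −78 → 0 °C
Reagents that add atoms: tert-butyl hydroperoxide, CC(C)(C)OO; triisopropylsilyl trifluoromethanesulfonate, CC(C)[Si](OS(=O)(=O)C(F)(F)F)(C(C)C)C(C)C
Why: Oxidation of a lithium acetylide by lithium tert-butyl peroxide (electrophilic oxygen transfer) gives the ynolate, and the bulky silyl triflate reacts at oxygen; excess acetylene and low temperature hold back disproportionation of the monolithium acetylide.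

Step 22
Reactants: 31 (3E,5R,6R)-6-ArB-5-ArD-7-[(tert-butyldimethylsilyl)oxy]-1-diazohept-3-en-2-one; 34 (ethynyloxy)triisopropylsilane
Product: 39 2-{(1S,2R)-2-ArB-1-ArD-3-[(tert-butyldimethylsilyl)oxy]propyl}-5-[(triisopropylsilyl)oxy]phenol, via vinylketene 35 (not isolated), via cyclobutenone 36 (not isolated), via dienylketene 37 (not isolated), via cyclohexadienone 38 (not isolated)
Conditions: hν (medium-pressure Hg lamp, Pyrex filter, >300 nm), 34 (3 equiv), ClCH2CH2Cl, 25 °C; then 80 °C
Reagents that add atoms: none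
Why: This is the Danheiser benzannulation in its photochemical Wolff variant; the closest known reaction type is the annulation of α-diazo enones with siloxyalkynes to resorcinol monosilyl ethers. Light expels N2 from 31 and the alkenyl group shifts to the carbene carbon, so vinylketene 35 forms with the former ketone carbon as ketene carbon. The nucleophilic CH carbon of the polarised alkyne 34 bonds to the ketene carbon in a [2+2] cycloaddition and gives 4-alkenylcyclobutenone 36 (C8a–C8 and C7–C6 formed). Warming opens the four-membered ring in a reversible four-electron electrocyclic step to dienylketene 37. Ring A is then closed by a six-electron disrotatory electrocyclisation (C8a–C4a) to dienone 38, which tautomerises to phenol 39. No stereocentre is created; C3 and C4 take no part in any bond change, and the E double bond keeps the C4–H away from the ketene. The regiochemistry (free OH ortho to C4, silyloxy group para) follows from the oxygen-polarised alkyne. Chemoselectivity needs the ketene to meet the alkyne before it dimerises, which is secured by excess 34, dilution, and light that the diazo enone absorbs but the aryl benzyl ethers do not.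

Step 23
Reactants: 39 2-{(1S,2R)-2-ArB-1-ArD-3-[(tert-butyldimethylsilyl)oxy]propyl}-5-[(triisopropylsilyl)oxy]phenol
Product: 40 4-[(1S,2R)-2-ArB-1-ArD-3-hydroxypropyl]benzene-1,3-diol
Conditions: Bu4NF, THF, 0 → 25 °C
Reagents that add atoms: none
Why: Fluoride-induced desilylation removes the alkyl and the aryl silyl ether in one operation; benzyl and methyl ethers are untouched.

Step 24
Reactants: 40 4-[(1S,2R)-2-ArB-1-ArD-3-hydroxypropyl]benzene-1,3-diol
Product: 41 (3R,4S)-3-ArB-4-ArD-chroman-7-ol
Conditions: PPh3, DIAD, THF (0.02 M), 0 → 25 °C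
Reagents that add atoms: none
Why: Mitsunobu etherification: the ortho phenol displaces the activated primary alcohol (6-exo-tet) and closes ring C; the para hydroxyl cannot reach C2 and dilution disfavours intermolecular alkylation; C3 and C4 are not involved.

Step 25
Reactants: 41 (3R,4S)-3-ArB-4-ArD-chroman-7-ol
Product: 42 (3R,4S)-4-{4-hydroxy-5-[(3R)-7-hydroxychroman-3-yl]-2-methoxyphenyl}-3-(2-hydroxy-4-methoxyphenyl)chroman-7-ol
Conditions: H2 (1 atm), Pd/C, EtOAc/MeOH, 25 °C
Reagents that add atoms: none
Why: Hydrogenolysis of the three aryl benzyl ethers; neither chroman has a benzylic C–O bond (O1 and O1′ sit on aryl carbons, C2 and C2′ are not benzylic), and the methyl ethers are inert.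

## Compound list

1 | 2-hydroxy-4-methoxybenzaldehyde | COc1ccc(C=O)c(O)c1 | starting material
2 | 2-(benzyloxy)-4-methoxybenzaldehyde | COc1ccc(C=O)c(OCc2ccccc2)c1 | intermediate
3 | N-{2-[2-(benzyloxy)-4-methoxyphenyl]-1-tosylethenyl}formamide (alkene geometry open) | COc1ccc(C=C(NC=O)S(=O)(=O)c2ccc(C)cc2)c(OCc2ccccc2)c1 | intermediate (not isolated)
4 | 2-[2-(benzyloxy)-4-methoxyphenyl]acetonitrile | COc1ccc(CC#N)c(OCc2ccccc2)c1 | intermediate
5 | 2-[2-(benzyloxy)-4-methoxyphenyl]acetic acid | COc1ccc(CC(=O)O)c(OCc2ccccc2)c1 | intermediate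
6 | 2-[2-(benzyloxy)-5-bromo-4-methoxyphenyl]acetic acid | COc1cc(OCc2ccccc2)c(CC(=O)O)cc1Br | intermediate
7 | (R)-4-benzyloxazolidin-2-one | O=C1N[C@H](Cc2ccccc2)CO1 | starting material
8 | 2-[2-(benzyloxy)-5-bromo-4-methoxyphenyl]acetic pivalic anhydride | COc1cc(OCc2ccccc2)c(CC(=O)OC(=O)C(C)(C)C)cc1Br | intermediate (not isolated)
9 | (R)-4-benzyl-3-{2-[2-(benzyloxy)-5-bromo-4-methoxyphenyl]acetyl}oxazolidin-2-one | COc1cc(OCc2ccccc2)c(CC(=O)N2[C@H](Cc3ccccc3)COC2=O)cc1Br | intermediate
10 | 2,4-dihydroxybenzaldehyde | O=Cc1ccc(O)cc1O | starting material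
11 | 4-(benzyloxy)-2-hydroxybenzaldehyde | O=Cc1ccc(OCc2ccccc2)cc1O | intermediate
12 | 4-(benzyloxy)-2-[(tert-butyldimethylsilyl)oxy]benzaldehyde | O=Cc1ccc(OCc2ccccc2)cc1O[Si](C)(C)C(C)(C)C | intermediate
13 | {4-(benzyloxy)-2-[(tert-butyldimethylsilyl)oxy]phenyl}methanol | OCc1ccc(OCc2ccccc2)cc1O[Si](C)(C)C(C)(C)C | intermediate
14 | 4-(benzyloxy)-2-[(tert-butyldimethylsilyl)oxy]benzyl bromide | BrCc1ccc(OCc2ccccc2)cc1O[Si](C)(C)C(C)(C)C | intermediate
15 | (R)-4-benzyl-3-[(2R)-2-[2-(benzyloxy)-5-bromo-4-methoxyphenyl]-3-{4-(benzyloxy)-2-[(tert-butyldimethylsilyl)oxy]phenyl}propanoyl]oxazolidin-2-one | COc1cc(OCc2ccccc2)c([C@@H](Cc2ccc(OCc3ccccc3)cc2O[Si](C)(C)C(C)(C)C)C(=O)N2[C@H](Cc3ccccc3)COC2=O)cc1Br | intermediate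
16 | (2R)-2-[2-(benzyloxy)-5-bromo-4-methoxyphenyl]-3-{4-(benzyloxy)-2-[(tert-butyldimethylsilyl)oxy]phenyl}propan-1-ol | COc1cc(OCc2ccccc2)c([C@@H](Cc2ccc(OCc3ccccc3)cc2O[Si](C)(C)C(C)(C)C)CO)cc1Br | intermediate (not isolated)
17 | 5-(benzyloxy)-2-{(2R)-2-[2-(benzyloxy)-5-bromo-4-methoxyphenyl]-3-hydroxypropyl}phenol | COc1cc(OCc2ccccc2)c([C@@H](Cc2ccc(OCc3ccccc3)cc2O)CO)cc1Br | intermediate
18 | (3R)-7-(benzyloxy)-3-[2-(benzyloxy)-5-bromo-4-methoxyphenyl]chromane | COc1cc(OCc2ccccc2)c([C@@H]2COc3cc(OCc4ccccc4)ccc3C2)cc1Br | intermediate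
19 | (S)-but-3-yn-2-ol | C[C@H](O)C#C | starting material
20 | 2-{[(2S,3E)-4-(4,4,5,5-tetramethyl-1,3,2-dioxaborolan-2-yl)but-3-en-2-yl]oxy}-4,4,5,5-tetramethyl-1,3,2-dioxaborolane | C[C@H](OB1OC(C)(C)C(C)(C)O1)/C=C/B1OC(C)(C)C(C)(C)O1 | intermediate (not isolated)
21 | (2S,3E)-4-(4,4,5,5-tetramethyl-1,3,2-dioxaborolan-2-yl)but-3-en-2-ol | C[C@H](O)/C=C/B1OC(C)(C)C(C)(C)O1 | intermediate
22 | (2S,3E)-4-ArD-but-3-en-2-ol | C[C@H](O)/C=C/c1cc([C@@H]2COc3cc(OCc4ccccc4)ccc3C2)c(OCc2ccccc2)cc1OC | intermediate
23 | (2S,3E)-4-ArD-but-3-en-2-yl 2-ArB-acetate | COc1ccc(CC(=O)O[C@@H](C)/C=C/c2cc([C@@H]3COc4cc(OCc5ccccc5)ccc4C3)c(OCc3ccccc3)cc2OC)c(OCc2ccccc2)c1 | intermediate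
24 | (Z)-trimethylsilyl ketene acetal of 23 (ArB cis to OSiMe3) | COc1ccc(/C=C(\O[Si](C)(C)C)O[C@@H](C)/C=C/c2cc([C@@H]3COc4cc(OCc5ccccc5)ccc4C3)c(OCc3ccccc3)cc2OC)c(OCc2ccccc2)c1 | intermediate (not isolated)
25 | trimethylsilyl (2R,3R,4E)-2-ArB-3-ArD-hex-4-enoate | COc1ccc([C@H](C(=O)O[Si](C)(C)C)[C@@H](/C=C/C)c2cc([C@@H]3COc4cc(OCc5ccccc5)ccc4C3)c(OCc3ccccc3)cc2OC)c(OCc2ccccc2)c1 | intermediate (not isolated)
26 | (2R,3R,4E)-2-ArB-3-ArD-hex-4-enoic acid | COc1ccc([C@H](C(=O)O)[C@@H](/C=C/C)c2cc([C@@H]3COc4cc(OCc5ccccc5)ccc4C3)c(OCc3ccccc3)cc2OC)c(OCc2ccccc2)c1 | intermediate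
27 | (2R,3R,4E)-2-ArB-3-ArD-hex-4-en-1-ol | COc1ccc([C@H](CO)[C@@H](/C=C/C)c2cc([C@@H]3COc4cc(OCc5ccccc5)ccc4C3)c(OCc3ccccc3)cc2OC)c(OCc2ccccc2)c1 | intermediate
28 | tert-butyl{[(2R,3R,4E)-2-ArB-3-ArD-hex-4-en-1-yl]oxy}dimethylsilane | COc1ccc([C@H](CO[Si](C)(C)C(C)(C)C)[C@@H](/C=C/C)c2cc([C@@H]3COc4cc(OCc5ccccc5)ccc4C3)c(OCc3ccccc3)cc2OC)c(OCc2ccccc2)c1 | intermediate
29 | (3E,5R,6R)-6-ArB-5-ArD-7-[(tert-butyldimethylsilyl)oxy]hept-3-en-2-one | COc1ccc([C@H](CO[Si](C)(C)C(C)(C)C)[C@@H](/C=C/C(C)=O)c2cc([C@@H]3COc4cc(OCc5ccccc5)ccc4C3)c(OCc3ccccc3)cc2OC)c(OCc2ccccc2)c1 | intermediate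
30 | (5E,7R,8R)-8-ArB-7-ArD-9-[(tert-butyldimethylsilyl)oxy]-1,1,1-trifluoronon-5-ene-2,4-dione | COc1ccc([C@H](CO[Si](C)(C)C(C)(C)C)[C@@H](/C=C/C(=O)CC(=O)C(F)(F)F)c2cc([C@@H]3COc4cc(OCc5ccccc5)ccc4C3)c(OCc3ccccc3)cc2OC)c(OCc2ccccc2)c1 | intermediate (not isolated)
31 | (3E,5R,6R)-6-ArB-5-ArD-7-[(tert-butyldimethylsilyl)oxy]-1-diazohept-3-en-2-one | COc1ccc([C@H](CO[Si](C)(C)C(C)(C)C)[C@@H](/C=C/C(=O)C=[N+]=[N-])c2cc([C@@H]3COc4cc(OCc5ccccc5)ccc4C3)c(OCc3ccccc3)cc2OC)c(OCc2ccccc2)c1 | intermediate
32 | acetylene | C#C | starting material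
33 | lithium ethynolate | [Li+].[O-]C#C | intermediate (not isolated)
34 | (ethynyloxy)triisopropylsilane (triisopropylsiloxyacetylene) | C#CO[Si](C(C)C)(C(C)C)C(C)C | intermediate
35 | (3E,5R,6R)-6-ArB-5-ArD-7-[(tert-butyldimethylsilyl)oxy]hepta-1,3-dien-1-one (vinylketene) | COc1ccc([C@H](CO[Si](C)(C)C(C)(C)C)[C@@H](/C=C/C=C=O)c2cc([C@@H]3COc4cc(OCc5ccccc5)ccc4C3)c(OCc3ccccc3)cc2OC)c(OCc2ccccc2)c1 | intermediate (not isolated)
36 | 4-[(1E,3R,4R)-4-ArB-3-ArD-5-[(tert-butyldimethylsilyl)oxy]pent-1-en-1-yl]-3-[(triisopropylsilyl)oxy]cyclobut-2-en-1-one (either configuration at ring C4) | COc1ccc([C@H](CO[Si](C)(C)C(C)(C)C)[C@@H](/C=C/C2C(=O)C=C2O[Si](C(C)C)(C(C)C)C(C)C)c2cc([C@@H]3COc4cc(OCc5ccccc5)ccc4C3)c(OCc3ccccc3)cc2OC)c(OCc2ccccc2)c1 | intermediate (not isolated)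
37 | (5E,7R,8R)-8-ArB-7-ArD-9-[(tert-butyldimethylsilyl)oxy]-3-[(triisopropylsilyl)oxy]nona-1,3,5-trien-1-one, C2 and C5 cis across C3=C4 (dienylketene) | COc1ccc([C@H](CO[Si](C)(C)C(C)(C)C)[C@@H](/C=C/C=C(/O[Si](C(C)C)(C(C)C)C(C)C)C=C=O)c2cc([C@@H]3COc4cc(OCc5ccccc5)ccc4C3)c(OCc3ccccc3)cc2OC)c(OCc2ccccc2)c1 | intermediate (not isolated)
38 | 6-{(1S,2R)-2-ArB-1-ArD-3-[(tert-butyldimethylsilyl)oxy]propyl}-3-[(triisopropylsilyl)oxy]cyclohexa-2,4-dien-1-one (either configuration at ring C6) | COc1ccc([C@H](CO[Si](C)(C)C(C)(C)C)[C@@H](C2C=CC(O[Si](C(C)C)(C(C)C)C(C)C)=CC2=O)c2cc([C@@H]3COc4cc(OCc5ccccc5)ccc4C3)c(OCc3ccccc3)cc2OC)c(OCc2ccccc2)c1 | intermediate (not isolated)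
39 | 2-{(1S,2R)-2-ArB-1-ArD-3-[(tert-butyldimethylsilyl)oxy]propyl}-5-[(triisopropylsilyl)oxy]phenol | COc1ccc([C@H](CO[Si](C)(C)C(C)(C)C)[C@@H](c2ccc(O[Si](C(C)C)(C(C)C)C(C)C)cc2O)c2cc([C@@H]3COc4cc(OCc5ccccc5)ccc4C3)c(OCc3ccccc3)cc2OC)c(OCc2ccccc2)c1 | intermediate
40 | 4-[(1S,2R)-2-ArB-1-ArD-3-hydroxypropyl]benzene-1,3-diol | COc1ccc([C@H](CO)[C@@H](c2ccc(O)cc2O)c2cc([C@@H]3COc4cc(OCc5ccccc5)ccc4C3)c(OCc3ccccc3)cc2OC)c(OCc2ccccc2)c1 | intermediate
41 | (3R,4S)-3-ArB-4-ArD-chroman-7-ol | COc1ccc([C@@H]2COc3cc(O)ccc3[C@H]2c2cc([C@@H]3COc4cc(OCc5ccccc5)ccc4C3)c(OCc3ccccc3)cc2OC)c(OCc2ccccc2)c1 | intermediate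
42 | (3R,4S)-4-{4-hydroxy-5-[(3R)-7-hydroxychroman-3-yl]-2-methoxyphenyl}-3-(2-hydroxy-4-methoxyphenyl)chroman-7-ol | COc1ccc([C@@H]2COc3cc(O)ccc3[C@H]2c2cc([C@@H]3COc4cc(O)ccc4C3)c(O)cc2OC)c(O)c1 | target

## Step count and least certain steps

Total step count: 25. Longest linear sequence: 19 (steps 1–5, 10–12, 14–20, 22–25).

**Step 22 (key step).**
- What may go wrong: capture of the vinylketene by the alkyne may lose out to ketene dimerisation, to photochemical E/Z isomerisation of the enone before nitrogen is lost, or to secondary photolysis. Thermal opening of the cyclobutenone may also stay incomplete. Ketenes with a single terminal substituent are short-lived, and the substrate carries four light-absorbing arenes.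
- Fallback, from 28 back to 39: the same ketene is made without light or diazo chemistry. Cross-metathesis of 28 with but-3-enoic acid gives (3E,5R,6R)-6-ArB-5-ArD-7-[(tert-butyldimethylsilyl)oxy]hept-3-enoic acid F1. Oxalyl chloride converts it into the acid chloride F2. Slow addition of Et3N to F2 and 34 in toluene at 25 °C generates vinylketene 35 by dehydrochlorination. Cycloaddition and heating to 80 °C then lead through 36–38 to 39.

**Step 21.**
- What may go wrong: monolithium acetylide may disproportionate to the dilithium compound before oxygen transfer, silylation may occur at carbon instead of oxygen, and the small silyl ynol ether may be lost on isolation. The parent member of this reagent class is the least documented one.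
- Fallback, from 31 back to 40: an alkyl ynol ether replaces the silyl ynol ether. Potassium tert-butoxide and trichloroethylene give tert-butyl (E)-1,2-dichlorovinyl ether F3. n-BuLi (2 equiv) followed by methanol gives tert-butoxyethyne F4. Irradiation of 31 with F4, removal of excess F4 under vacuum and heating to 80 °C give 2-{(1S,2R)-2-ArB-1-ArD-3-[(tert-butyldimethylsilyl)oxy]propyl}-5-tert-butoxyphenol F5. Dilute trifluoroacetic acid with triethylsilane as cation trap at 0 °C, then K2CO3/MeOH, cleaves the aryl tert-butyl ether and the primary silyl ether and delivers 40.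

**Step 19.**
- What may go wrong: initiation may be slow at an internal alkene next to a fully substituted allylic carbon, and ruthenium hydride species may shift the double bond into conjugation with ring D, which would erase C4.
- Fallback, from 28 back to 29: oxidative cleavage replaces metathesis. OsO4 (catalytic), NaIO4 and 2,6-lutidine in dioxane/water cleave the propenyl group to (2R,3R)-3-ArB-2-ArD-4-[(tert-butyldimethylsilyl)oxy]butanal F6. Crude F6 is treated at once with 1-(triphenylphosphoranylidene)propan-2-one in CH2Cl2 at 25 °C (Wittig olefination) to give 29. The neutral ylide limits epimerisation of the α-aryl aldehyde.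

**Step 16.**
- What may go wrong: stereochemical fidelity may be lost through leakage in enolate geometry, through ionisation of the electron-rich allylic ester before the concerted shift, or through fragmentation of the arylacetate enolate to an aryl ketene.
- Fallback, from 18 and 5 back to 29: both centres are set by catalysts instead of by chirality transfer.
  - Suzuki–Miyaura coupling of 18 with (E)-3-(4,4,5,5-tetramethyl-1,3,2-dioxaborolan-2-yl)prop-2-en-1-ol gives (E)-3-ArD-prop-2-en-1-ol F7, and Boc2O gives its tert-butyl carbonate F8.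
  - Acid 5 is converted with pentafluorophenol and EDC·HCl into pentafluorophenyl 2-ArB-acetate F9.
  - F8 and F9 are joined by dual catalysis with an iridium phosphoramidite complex formed from [Ir(cod)Cl]2 and a chiral isothiourea (benzotetramisole), each enantiomer chosen for the (R) configuration at its own centre. This gives the branched ester, pentafluorophenyl (2R,3R)-2-ArB-3-ArD-pent-4-enoate F10.
  - LiAlH4 gives (2R,3R)-2-ArB-3-ArD-pent-4-en-1-ol F11, and TBSCl gives its silyl ether F12.
  - Cross-metathesis of the terminal alkene of F12 with methyl vinyl ketone returns to 29.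

## Further compounds

F1 | step 22 | (3E,5R,6R)-6-ArB-5-ArD-7-[(tert-butyldimethylsilyl)oxy]hept-3-enoic acid | COc1ccc([C@H](CO[Si](C)(C)C(C)(C)C)[C@@H](/C=C/CC(=O)O)c2cc([C@@H]3COc4cc(OCc5ccccc5)ccc4C3)c(OCc3ccccc3)cc2OC)c(OCc2ccccc2)c1
F2 | step 22 | (3E,5R,6R)-6-ArB-5-ArD-7-[(tert-butyldimethylsilyl)oxy]hept-3-enoyl chloride | COc1ccc([C@H](CO[Si](C)(C)C(C)(C)C)[C@@H](/C=C/CC(=O)Cl)c2cc([C@@H]3COc4cc(OCc5ccccc5)ccc4C3)c(OCc3ccccc3)cc2OC)c(OCc2ccccc2)c1
F3 | step 21 | tert-butyl (E)-1,2-dichlorovinyl ether | CC(C)(C)O/C(Cl)=C\Cl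
F4 | step 21 | tert-butoxyethyne | CC(C)(C)OC#C
F5 | step 21 | 2-{(1S,2R)-2-ArB-1-ArD-3-[(tert-butyldimethylsilyl)oxy]propyl}-5-tert-butoxyphenol | COc1ccc([C@H](CO[Si](C)(C)C(C)(C)C)[C@@H](c2ccc(OC(C)(C)C)cc2O)c2cc([C@@H]3COc4cc(OCc5ccccc5)ccc4C3)c(OCc3ccccc3)cc2OC)c(OCc2ccccc2)c1
F6 | step 19 | (2R,3R)-3-ArB-2-ArD-4-[(tert-butyldimethylsilyl)oxy]butanal | COc1ccc([C@H](CO[Si](C)(C)C(C)(C)C)[C@@H](C=O)c2cc([C@@H]3COc4cc(OCc5ccccc5)ccc4C3)c(OCc3ccccc3)cc2OC)c(OCc2ccccc2)c1
F7 | step 16 | (E)-3-ArD-prop-2-en-1-ol | OC/C=C/c1cc([C@@H]2COc3cc(OCc4ccccc4)ccc3C2)c(OCc2ccccc2)cc1OC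
F8 | step 16 | tert-butyl (E)-3-ArD-prop-2-en-1-yl carbonate | CC(C)(C)OC(=O)OC/C=C/c1cc([C@@H]2COc3cc(OCc4ccccc4)ccc3C2)c(OCc2ccccc2)cc1OC
F9 | step 16 | pentafluorophenyl 2-ArB-acetate | COc1ccc(CC(=O)Oc2c(F)c(F)c(F)c(F)c2F)c(OCc2ccccc2)c1
F10 | step 16 | pentafluorophenyl (2R,3R)-2-ArB-3-ArD-pent-4-enoate | COc1ccc([C@H](C(=O)Oc2c(F)c(F)c(F)c(F)c2F)[C@@H](C=C)c2cc([C@@H]3COc4cc(OCc5ccccc5)ccc4C3)c(OCc3ccccc3)cc2OC)c(OCc2ccccc2)c1
F11 | step 16 | (2R,3R)-2-ArB-3-ArD-pent-4-en-1-ol | COc1ccc([C@H](CO)[C@@H](C=C)c2cc([C@@H]3COc4cc(OCc5ccccc5)ccc4C3)c(OCc3ccccc3)cc2OC)c(OCc2ccccc2)c1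
F12 | step 16 | tert-butyl{[(2R,3R)-2-ArB-3-ArD-pent-4-en-1-yl]oxy}dimethylsilane | COc1ccc([C@H](CO[Si](C)(C)C(C)(C)C)[C@@H](C=C)c2cc([C@@H]3COc4cc(OCc5ccccc5)ccc4C3)c(OCc3ccccc3)cc2OC)c(OCc2ccccc2)c1
A1 | alternative 1 | (E)-2-(2-ArD-ethenyl)-4,4,5,5-tetramethyl-1,3,2-dioxaborolane | CC1(C)OB(/C=C/c2cc([C@@H]3COc4cc(OCc5ccccc5)ccc4C3)c(OCc3ccccc3)cc2OC)OC1(C)C
A2 | alternative 1 | [2-(benzyloxy)-4-methoxyphenyl]lithium | [Li]c1ccc(OC)cc1OCc1ccccc1
A3 | alternative 1 | 4-(benzyloxy)-2-(methoxymethoxy)phenyl trifluoromethanesulfonate | COCOc1cc(OCc2ccccc2)ccc1OS(=O)(=O)C(F)(F)F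
A4 | alternative 1 | 1,2,2-triarylethyl pinacol boronate (ring B on the boron-bearing carbon; ring A and ring D on the next carbon) | COc1ccc([C@H](B2OC(C)(C)C(C)(C)O2)[C@@H](c2ccc(OCc3ccccc3)cc2OCOC)c2cc([C@@H]3COc4cc(OCc5ccccc5)ccc4C3)c(OCc3ccccc3)cc2OC)c(OCc2ccccc2)c1
A5 | alternative 2 | 2-nitroalkene of seco-chroman 2 (tri-O-benzyl chroman 1 with a 1-silyloxy-4-nitropent-4-en-2-yl group on ring D) | COc1ccc([C@@H]2COc3cc(OCc4ccccc4)ccc3[C@H]2c2cc([C@@H](CC(=C)[N+](=O)[O-])CO[Si](c3ccccc3)(c3ccccc3)C(C)(C)C)c(OCc3ccccc3)cc2OC)c(OCc2ccccc2)c1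
A6 | alternative 2 | 1-methoxy-1,3-bis(trimethylsilyloxy)buta-1,3-diene | COC(O[Si](C)(C)C)=CC(=C)O[Si](C)(C)C
A7 | alternative 2 | seco-chroman 2 with ring E as free 4-alkylresorcinol | COc1ccc([C@@H]2COc3cc(OCc4ccccc4)ccc3[C@H]2c2cc([C@@H](Cc3ccc(O)cc3O)CO[Si](c3ccccc3)(c3ccccc3)C(C)(C)C)c(OCc3ccccc3)cc2OC)c(OCc2ccccc2)c1
A8 | alternative 3 | ring D phenol with open ring C (3-benzyloxyphenyl ether of the C2 alcohol, C4 as CH2) | COc1ccc([C@@H](Cc2cc([C@@H]3COc4cc(OCc5ccccc5)ccc4C3)c(O)cc2OC)COc2cccc(OCc3ccccc3)c2)c(OCc2ccccc2)c1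
A9 | alternative 3 | p-quinone methide at C4 (exocyclic alkene geometry open) | COC1=CC(=O)C([C@@H]2COc3cc(OCc4ccccc4)ccc3C2)=CC1=C[C@@H](COc1cccc(OCc2ccccc2)c1)c1ccc(OC)cc1OCc1ccccc1
A10 | alternative 3 | tri-O-benzyl target with free ring D phenol | COc1ccc([C@@H]2COc3cc(OCc4ccccc4)ccc3[C@H]2c2cc([C@@H]3COc4cc(OCc5ccccc5)ccc4C3)c(O)cc2OC)c(OCc2ccccc2)c1
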